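**Retrosynthetic overview**
1. Target 15 ⇐ deschloro depside 14 by late chlorination at C5' of ring B, the only aromatic C–H in the molecule.
2. 14 ⇐ depside C–O ester bond between ring B acid 11 (bis-benzyl ether) and the 4-OH of ring A phenol 9, then debenzylation.
3. Both 9 and 11 ⇐ one common arene, methyl 2,4-dihydroxy-3,6-dimethylbenzoate 6 (9 by C5 formylation and hydrogenolysis to methyl; 11 by benzylation and saponification).
4. 6 ⇐ aromatisation of cyclohexane-1,3-dione 4 ⇐ key C–C bond: intermolecular Michael addition of methyl 3-oxopentanoate 1 to methyl crotonate 2, closed by a Claisen (Dieckmann-type) condensation.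
5. Ring order: the six-membered carbocycle is built once (step 1), aromatised, and then serves as both ring A and ring B.

Assumption: the target has no stereocentre (it is achiral), so no stereocontrol is needed. Ring A is the methyl benzoate ring (unprimed locants) and ring B is the chlorinated acyl ring (primed locants).

**Route**

Step 1
Reactants: 1 methyl 3-oxopentanoate; 2 methyl (E)-but-2-enoate (methyl crotonate)
Product: 4 methyl 3,6-dimethyl-2,4-dioxocyclohexane-1-carboxylate, via Michael adduct 3 (not isolated)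
Conditions: NaOMe (1.1 equiv), MeOH, reflux, 18 h; then 2 M HCl, 0 °C
Reagents that add atoms: none
Why: Intermolecular Michael addition of the β-keto ester carbon to the crotonate, then intramolecular Claisen (Dieckmann-type) closure of the ethyl-ketone enolate onto the δ-ester, is driven by formation of the stabilised β-diketone enolate; the three stereocentres formed are uncontrolled and are erased in step 2.

Step 2
Reactants: 4 methyl 3,6-dimethyl-2,4-dioxocyclohexane-1-carboxylate
Product: 5 methyl 5-bromo-2,4-dihydroxy-3,6-dimethylbenzoate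
Conditions: Br2 (2.05 equiv), AcOH, 15 °C to rt; pour into water, filter
Reagents that add atoms: bromine, BrBr
Why: Oxidative aromatisation by α-bromination of the dione enol and loss of HBr, with the second equivalent of bromine substituting the only free ring position (electrophilic aromatic substitution), so a single crystalline product results.

Step 3
Reactants: 5 methyl 5-bromo-2,4-dihydroxy-3,6-dimethylbenzoate
Product: 6 methyl 2,4-dihydroxy-3,6-dimethylbenzoate
Conditions: H2 (1 atm), 10% Pd/C, NaOAc (1.2 equiv), MeOH, rt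
Reagents that add atoms: none
Why: Catalytic hydrodehalogenation of the aryl C–Br bond with acetate as HBr scavenger leaves the ester and phenols untouched.

Step 4
Reactants: 6 methyl 2,4-dihydroxy-3,6-dimethylbenzoate
Product: 8 methyl 5-formyl-2,4-dihydroxy-3,6-dimethylbenzoate, via α-chloro ether 7 (not isolated)
Conditions: Cl2CHOMe (1.5 equiv), TiCl4 (2.5 equiv), CH2Cl2, 0 °C to rt; then ice/1 M HCl
Reagents that add atoms: dichloromethyl methyl ether, COC(Cl)Cl; water, O
Why: Rieche formylation places the electrophile on the only free ring carbon (ortho to the 4-OH, para to the 2-OH), and aqueous work-up hydrolyses the α-chloro ether to the aldehyde.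

Step 5
Reactants: 8 methyl 5-formyl-2,4-dihydroxy-3,6-dimethylbenzoate
Product: 9 methyl 2,4-dihydroxy-3,5,6-trimethylbenzoate
Conditions: H2 (3 atm), 10% Pd/C, AcOH, cat. HCl, rt
Reagents that add atoms: none
Why: Acid-promoted catalytic hydrogenolysis of a hydroxy-activated aryl aldehyde runs through the benzylic alcohol to the methyl group without touching the ester.

Step 6
Reactants: 6 methyl 2,4-dihydroxy-3,6-dimethylbenzoate
Product: 10 methyl 2,4-bis(benzyloxy)-3,6-dimethylbenzoate
Conditions: BnBr (2.5 equiv), K2CO3 (3 equiv), DMF, 70 °C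
Reagents that add atoms: benzyl bromide, BrCc1ccccc1
Why: Williamson etherification; excess reagent and heat are used so that the chelated 2-OH is alkylated as well as the 4-OH.

Step 7
Reactants: 10 methyl 2,4-bis(benzyloxy)-3,6-dimethylbenzoate
Product: 11 2,4-bis(benzyloxy)-3,6-dimethylbenzoic acid
Conditions: KOH, DMSO/H2O (4:1), 90 °C; then aq HCl
Reagents that add atoms: potassium hydroxide, [K+].[OH-]
Why: Saponification of the di-ortho-substituted ester needs the poorly solvated hydroxide available in DMSO; benzyl ethers are stable, and the protected acid does not decarboxylate.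

Step 8
Reactants: 11 2,4-bis(benzyloxy)-3,6-dimethylbenzoic acid (1.1 equiv); 9 methyl 2,4-dihydroxy-3,5,6-trimethylbenzoate
Product: 13 methyl 4-{[2,4-bis(benzyloxy)-3,6-dimethylbenzoyl]oxy}-2-hydroxy-3,5,6-trimethylbenzoate, via mixed trifluoroacetic anhydride 12 (not isolated)
Conditions: TFAA (4 equiv), toluene, rt, 6–16 h; then aq NaHCO3
Reagents that add atoms: none
Why: Mixed-anhydride esterification: TFAA turns the hindered acid into an acylium-like electrophile that acylates the free 4-OH of 9, while the 2-OH is chelated to the ester and ring A has no free carbon for Friedel–Crafts acylation.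

Step 9
Reactants: 13 methyl 4-{[2,4-bis(benzyloxy)-3,6-dimethylbenzoyl]oxy}-2-hydroxy-3,5,6-trimethylbenzoate
Product: 14 methyl 4-[(2,4-dihydroxy-3,6-dimethylbenzoyl)oxy]-2-hydroxy-3,5,6-trimethylbenzoate
Conditions: H2 (1 atm), 10% Pd/C, EtOAc, rt
Reagents that add atoms: none
Why: Hydrogenolysis of the two benzyl ethers under neutral conditions leaves the aryl ester and the methyl ester intact, and no aryl chloride is present yet to be lost.

Step 10
Reactants: 14 methyl 4-[(2,4-dihydroxy-3,6-dimethylbenzoyl)oxy]-2-hydroxy-3,5,6-trimethylbenzoate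
Product: 15 methyl 4-[(5-chloro-2,4-dihydroxy-3,6-dimethylbenzoyl)oxy]-2-hydroxy-3,5,6-trimethylbenzoate (the target)
Conditions: SO2Cl2 (1.05 equiv), Et2O, 0 °C to rt
Reagents that add atoms: sulfuryl chloride, O=S(=O)(Cl)Cl
Why: Electrophilic aromatic chlorination can only substitute at C5' of ring B, the single aromatic C–H, which is ortho to the 4'-OH and para to the 2'-OH; one equivalent at low temperature limits ipso attack.

**Compound list**
1 | methyl 3-oxopentanoate | CCC(=O)CC(=O)OC | starting material
2 | methyl (E)-but-2-enoate | C/C=C/C(=O)OC | starting material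
3 | dimethyl 3-methyl-2-propanoylpentanedioate (diastereomer mixture, not isolated) | CCC(=O)C(C(=O)OC)C(C)CC(=O)OC | intermediate
4 | methyl 3,6-dimethyl-2,4-dioxocyclohexane-1-carboxylate (mixture of diastereomers and enol tautomers) | COC(=O)C1C(C)CC(=O)C(C)C1=O | intermediate
5 | methyl 5-bromo-2,4-dihydroxy-3,6-dimethylbenzoate | COC(=O)c1c(C)c(Br)c(O)c(C)c1O | intermediate
6 | methyl 2,4-dihydroxy-3,6-dimethylbenzoate | COC(=O)c1c(C)cc(O)c(C)c1O | intermediate
7 | methyl 5-[chloro(methoxy)methyl]-2,4-dihydroxy-3,6-dimethylbenzoate (racemic, not isolated) | COC(=O)c1c(C)c(C(Cl)OC)c(O)c(C)c1O | intermediate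
8 | methyl 5-formyl-2,4-dihydroxy-3,6-dimethylbenzoate | COC(=O)c1c(C)c(C=O)c(O)c(C)c1O | intermediate
9 | methyl 2,4-dihydroxy-3,5,6-trimethylbenzoate | COC(=O)c1c(C)c(C)c(O)c(C)c1O | intermediate
10 | methyl 2,4-bis(benzyloxy)-3,6-dimethylbenzoate | COC(=O)c1c(C)cc(OCc2ccccc2)c(C)c1OCc1ccccc1 | intermediate
11 | 2,4-bis(benzyloxy)-3,6-dimethylbenzoic acid | OC(=O)c1c(C)cc(OCc2ccccc2)c(C)c1OCc1ccccc1 | intermediate
12 | 2,4-bis(benzyloxy)-3,6-dimethylbenzoic trifluoroacetic anhydride (not isolated) | O=C(OC(=O)C(F)(F)F)c1c(C)cc(OCc2ccccc2)c(C)c1OCc1ccccc1 | intermediate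
13 | methyl 4-{[2,4-bis(benzyloxy)-3,6-dimethylbenzoyl]oxy}-2-hydroxy-3,5,6-trimethylbenzoate | COC(=O)c1c(C)c(C)c(OC(=O)c2c(C)cc(OCc3ccccc3)c(C)c2OCc2ccccc2)c(C)c1O | intermediate
14 | methyl 4-[(2,4-dihydroxy-3,6-dimethylbenzoyl)oxy]-2-hydroxy-3,5,6-trimethylbenzoate | COC(=O)c1c(C)c(C)c(OC(=O)c2c(C)cc(O)c(C)c2O)c(C)c1O | intermediate
15 | methyl 4-[(5-chloro-2,4-dihydroxy-3,6-dimethylbenzoyl)oxy]-2-hydroxy-3,5,6-trimethylbenzoate | COC(=O)c1c(C)c(C)c(OC(=O)c2c(C)c(Cl)c(O)c(C)c2O)c(C)c1O | target

**Step count and risks**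
Total steps: 10. Longest linear sequence: 8 steps (1, 2, 3, 4, 5, 8, 9, 10; the branch through 6 and 7 is equally long).

The three steps most likely to fail:

Step 8 (esterification of a di-ortho-substituted acid with a phenol flanked by two methyl groups, and 4-OH versus 2-OH selectivity). The fallback sets out from 11 and comes back at 13. The acid is converted with oxalyl chloride and catalytic DMF in CH2Cl2 into 2,4-bis(benzyloxy)-3,6-dimethylbenzoyl chloride F1. Phenol 9 is deprotonated with one equivalent of NaH in THF at 0 °C, which forms the phenoxide of the more acidic 4-OH (para to the ester) and leaves the chelated 2-OH protonated. This phenoxide is acylated by the acid chloride with catalytic DMAP to give 13. The acid-mediated acylium pathway is thus replaced by nucleophilic acylation of a preformed phenoxide.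

Step 10 (late chlorination; risk of ipso attack or over-chlorination of the free depside). The fallback sets out from 6 and comes back at 15, with the chlorine introduced first. Chlorination of 6 with SO2Cl2 in Et2O at 0 °C gives methyl 5-chloro-2,4-dihydroxy-3,6-dimethylbenzoate F2. Benzylation (BnBr, K2CO3, DMF) gives methyl 2,4-bis(benzyloxy)-5-chloro-3,6-dimethylbenzoate F3. Saponification (KOH, DMSO/H2O) gives 2,4-bis(benzyloxy)-5-chloro-3,6-dimethylbenzoic acid F4. TFAA in toluene converts this into 2,4-bis(benzyloxy)-5-chloro-3,6-dimethylbenzoic trifluoroacetic anhydride F5, which acylates 9 to give methyl 4-{[2,4-bis(benzyloxy)-5-chloro-3,6-dimethylbenzoyl]oxy}-2-hydroxy-3,5,6-trimethylbenzoate F6. The benzyl ethers are then removed with BCl3 and pentamethylbenzene in CH2Cl2 at −78 °C, not by hydrogenolysis, so that the aryl chloride survives, giving 15.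

Step 5 (hydrogenolysis of the chelated aldehyde may stall at the benzylic alcohol or give diarylmethane by-products). The fallback sets out from bromide 5 and comes back at 9, bypassing steps 3 to 5 for ring A by a cross-coupling methylation. Benzylation of 5 (BnBr, K2CO3, DMF) gives methyl 2,4-bis(benzyloxy)-5-bromo-3,6-dimethylbenzoate F7. Suzuki–Miyaura coupling with trimethylboroxine (Pd(OAc)2, SPhos, K3PO4, toluene/H2O, 100 °C) gives methyl 2,4-bis(benzyloxy)-3,5,6-trimethylbenzoate F8. Hydrogenolysis (H2, 10% Pd/C, EtOAc) then gives 9.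

**Further compounds**
F1 | step 8 | 2,4-bis(benzyloxy)-3,6-dimethylbenzoyl chloride | O=C(Cl)c1c(C)cc(OCc2ccccc2)c(C)c1OCc1ccccc1
F2 | step 10 | methyl 5-chloro-2,4-dihydroxy-3,6-dimethylbenzoate | COC(=O)c1c(C)c(Cl)c(O)c(C)c1O
F3 | step 10 | methyl 2,4-bis(benzyloxy)-5-chloro-3,6-dimethylbenzoate | COC(=O)c1c(C)c(Cl)c(OCc2ccccc2)c(C)c1OCc1ccccc1
F4 | step 10 | 2,4-bis(benzyloxy)-5-chloro-3,6-dimethylbenzoic acid | OC(=O)c1c(C)c(Cl)c(OCc2ccccc2)c(C)c1OCc1ccccc1
F5 | step 10 | 2,4-bis(benzyloxy)-5-chloro-3,6-dimethylbenzoic trifluoroacetic anhydride | O=C(OC(=O)C(F)(F)F)c1c(C)c(Cl)c(OCc2ccccc2)c(C)c1OCc1ccccc1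
F6 | step 10 | methyl 4-{[2,4-bis(benzyloxy)-5-chloro-3,6-dimethylbenzoyl]oxy}-2-hydroxy-3,5,6-trimethylbenzoate | COC(=O)c1c(C)c(C)c(OC(=O)c2c(C)c(Cl)c(OCc3ccccc3)c(C)c2OCc2ccccc2)c(C)c1O
F7 | step 5 | methyl 2,4-bis(benzyloxy)-5-bromo-3,6-dimethylbenzoate | COC(=O)c1c(C)c(Br)c(OCc2ccccc2)c(C)c1OCc1ccccc1
F8 | step 5 | methyl 2,4-bis(benzyloxy)-3,5,6-trimethylbenzoate | COC(=O)c1c(C)c(C)c(OCc2ccccc2)c(C)c1OCc1ccccc1
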